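The amounts that stop moving are what I read first. At 30.0 h the starting material stands at 21.6% in Friday's run, 21.3% in Tuesday's and 20.9% in Monday's, although Monday's loading is twice Friday's.

| setting | Friday's | Tuesday's | Monday's | red | violet | green |
|---|---|---|---|---|---|---|
| starting material | 12 mM | 12 mM | 12 mM | 12 mM | 12 mM | 12 mM |
| second substrate | 1 equiv | 1 equiv | 1 equiv | 1.00 equiv | 1.00 equiv | 1.00 equiv |
| coupling partner | 1.2 equiv | 1.2 equiv | 1.2 equiv | 1.20 equiv | 1.20 equiv | 1.20 equiv |
| protic impurity | 2.4 mM | 2.4 mM | 2.4 mM | 2.40 mM | 2.40 mM | 2.40 mM |
| free catalyst | 2.3 mol% | 3.9 mol% | 4.8 mol% | 2.5 mol% | 3.8 mol% | 5.6 mol% |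
| remark | run made earlier | run made earlier | run made earlier |  |  |  |
| time |  |  |  | 2.5 d | 2.5 d | 2.5 d |

| run | time / h | starting material / % | target / % | catalyst intermediate A / % | uncatalysed product / % |
|---|---|---|---|---|---|
| Friday's | 2.50 | 70.1 | 16.8 | 1.8 | 11.2 |
| Friday's | 8.00 | 40.6 | 36.9 | 1.2 | 21.2 |
| Friday's | 15.0 | 27.5 | 46.0 | 1.0 | 25.2 |
| Friday's | 20.0 | 23.6 | 48.7 | 0.9 | 26.0 |
| Friday's | 30.0 | 21.6 | 50.7 | 0.2 | 27.2 |
| Tuesday's | 6.00 | 37.1 | 45.5 | 2.8 | 14.6 |
| Tuesday's | 12.0 | 23.9 | 57.1 | 1.4 | 17.7 |
| Tuesday's | 20.0 | 20.7 | 59.6 | 0 | 18.5 |
| Tuesday's | 25.0 | 20.4 | 60.2 | 0.6 | 18.4 |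
| Tuesday's | 30.0 | 21.3 | 60.2 | 0.6 | 18.0 |
| Monday's | 6.00 | 32.6 | 51.7 | 3.1 | 12.9 |
| Monday's | 12.0 | 21.6 | 61.3 | 1.6 | 14.7 |
| Monday's | 20.0 | 20.8 | 63.7 | 0.6 | 15.5 |
| Monday's | 25.0 | 21.1 | 63.6 | 0.1 | 15.4 |
| Monday's | 30.0 | 20.9 | 63.4 | 0 | 15.3 |

(each reading ± 0.3 percentage points)

- the numbers in the tables scatter with a standard deviation of 0.3 percentage points

- which of these there is most of at the end, counted by the starting material in it, red (target / catalyst intermediate A / uncatalysed product / starting material)
- which of these there is most of at the end, counted by the starting material in it, violet (target / catalyst intermediate A / uncatalysed product / starting material)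
- which of these there is most of at the end, counted by the starting material in it, green (target / catalyst intermediate A / uncatalysed product / starting material)
- the largest of these amounts at the end, in percent of the starting material charged, red
- the largest of these amounts at the end, in percent of the starting material charged, violet
- the largest of these amounts at the end, in percent of the starting material charged, green

So the loading moves the split, not the stop. I assume the stop comes from the coupling partner as limiting reagent; no reading shows this directly. c(protic impurity) = 2.4 mM is 20.0% of c(starting material), and the partner's charge less that share still exceeds what was converted. I therefore reckon from the balance itself: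

stop = 21.3% of the starting material left

converted = 78.7%

price = 1.2 equiv / converted = 1.52

I carry this price, the coupling partner charged per unit of starting material converted at the stop. Red, violet and green share the partner charge of 1.20 equiv, so I expect the same 78.7% converted in each, and the loading has to divide it.

The split of target over uncatalysed product reads 1.86 on Friday and 4.14 on Monday. Extended along that line to 5.6 mol%, it gives:

green split = 4.87

green target = 65.3%

So I charge green next as written, to test the split. The partner is what I raise in the run after it: at this price the 21.3% left at the stop asks for a further 0.324 of partner per unit of starting material charged.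

The forecast names target as the leader in red, target in violet and target in green, with 52.8%, 59.7% and 65.3%. It sees the same stop but says the impurity "evidently uses up a stoichiometric partner", where I put the stop on the price.

Red ends with 52.9% of target and violet with 60.0%. Green ends with 65.4% of target, more than its 20.9% of starting material, and 0.011% of its charged coupling partner is left unbound.

    starting material + free catalyst ⇌ catalyst intermediate A (K = 2000 L mol⁻¹, k = 5.00 L mol⁻¹ s⁻¹)
    coupling partner + catalyst intermediate A → free catalyst + target (k = 0.0770 L mol⁻¹ s⁻¹)
    second substrate + free catalyst ⇌ catalyst intermediate B (K = 6700 L mol⁻¹, k = 0.190 L mol⁻¹ s⁻¹)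
    coupling partner + catalyst intermediate B → free catalyst + second product (k = 0.130 L mol⁻¹ s⁻¹)
    starting material + coupling partner → uncatalysed product (k = 0.00120 L mol⁻¹ s⁻¹)
    second substrate + catalyst intermediate B → spent catalyst (k = 0.00170 L mol⁻¹ s⁻¹)
    coupling partner + protic impurity → quenched reagent (k = 0.00160 L mol⁻¹ s⁻¹)

Green's own ending puts the price at 1.52, against the 1.52 I carried. The neighbour flask is green with 0.720 equiv of coupling partner. At the carried price that charge leaves 52.6% of the starting material, and that flask ends with 50.8%.

The data are calculated with constants of no real substance, and the scatter is random.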